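**Retrosynthetic overview**
1. The three β-aryl ether side chains are cut at C7–C8 (auxiliary-controlled aldol of an aryloxyacetyl imide with vanillin acetate) and at O–CH2 (phenol alkylation). Unit B (threo, 7R,8R) is built first, units A (erythro, 7R,8S) and C (erythro, 7S,8R) together, followed by one reductive cleavage.
2. The core, (7R,7'R,8S,8'S)-syringaresinol, is traced to a C2-symmetric tetraol; a double benzylic cyclodehydration closes both tetrahydrofuran rings at once with the aryl groups exo.
3. The tetraol comes from a bicyclic bis-hemiketal made by a twofold acetal [1,2]-Wittig ring contraction (1,3-dioxane to 2-aryl-tetrahydrofuran-2-olate, twice) of 1,3:2,4-di-O-arylidene-D-threitol; C8 and C8' are the two threitol stereocentres.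
4. Aromatic building blocks: syringaldehyde from p-cresol, vanillin from catechol and glyoxylic acid.
5. Ring order: two 1,3-dioxanes (acetalisation), then two tetrahydrofuran hemiketals (contraction), opened by reduction, then both furofuran rings (cyclodehydration).

Assumption: D-threitol, both enantiomers of 4-benzyloxazolidin-2-one (recoverable auxiliaries, treated as reagents) and the common silyl, acyl and methyl transfer reagents are purchased.

Lignan numbering is used for the side chains (C7 benzylic, C8 ether carbon, C9 CH2OH). The two syringyl rings of the core are called ring S1 (carries units B and A) and ring S2 (carries unit C).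

**Route**

Step 1
Reactants: 1 p-cresol
Product: 4 3,5-dibromo-4-hydroxybenzaldehyde, via 2,6-dibromo-4-methylphenol 2 (not isolated), via 2,6-dibromo-4-(dibromomethyl)phenol 3 (not isolated)
Conditions: Br2 (2 equiv), o-dichlorobenzene, 35 °C; Br2 (2 equiv), 150 °C; H2O, 100 °C
Reagents that add atoms: bromine BrBr; water O
Why: The phenol directs electrophilic aromatic bromination to both ortho positions, the hot second bromination is a benzylic radical substitution to the benzal bromide, and hydrolysis of the gem-dibromide unveils the aldehyde (an established one-pot process).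

Step 2
Reactants: 4 3,5-dibromo-4-hydroxybenzaldehyde
Product: 5 syringaldehyde
Conditions: NaOMe, CuCl (cat.), MeOH–DMF, 110 °C; aq. HCl work-up
Reagents that add atoms: sodium methoxide [Na+].[O-]C
Why: Copper-catalysed Ullmann-type nucleophilic aromatic substitution replaces both aryl bromides by methoxide without touching the aldehyde.

Step 3
Reactants: 5 syringaldehyde
Product: 6 3,5-dimethoxy-4-(triisopropylsilyloxy)benzaldehyde
Conditions: TIPSOTf, 2,6-lutidine, CH2Cl2, 0 °C
Reagents that add atoms: triisopropylsilyl triflate CC(C)[Si](OS(=O)(=O)C(F)(F)F)(C(C)C)C(C)C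
Why: Silylation of the hindered phenol gives a base-stable ether that has no benzylic or allylic C–H of its own and so survives the strongly basic key step.

Step 4
Reactants: 6 3,5-dimethoxy-4-(triisopropylsilyloxy)benzaldehyde (2 equiv); 7 D-threitol
Product: 8 1,3:2,4-di-O-[(S)-3,5-dimethoxy-4-(triisopropylsilyloxy)benzylidene]-D-threitol
Conditions: 10-camphorsulfonic acid (cat.), toluene–DMF, 70 °C, reduced pressure (azeotropic removal of water)
Reagents that add atoms: none
Why: Acid-catalysed acetalisation under thermodynamic control gives the cis-fused bis-1,3-dioxane (the 1,3:2,4 pattern known from dibenzylidene alditols) with both aryl groups equatorial, leaving the two threitol stereocentres untouched.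

Step 5
Reactants: 8 1,3:2,4-di-O-[(S)-3,5-dimethoxy-4-(triisopropylsilyloxy)benzylidene]-D-threitol
Product: 10 (2S,3S)-1,4-bis[3,5-dimethoxy-4-(triisopropylsilyloxy)phenyl]-2,3-bis(hydroxymethyl)butane-1,4-diol (mixture of C1/C4 epimers), via bicyclic bis-hemiketal 9 (not isolated)
Conditions: n-BuLi, KOt-Bu, 2,2,6,6-tetramethylpiperidine (3 equiv each), THF, −78 to −30 °C; AcOH, MeOH, −78 °C; NaBH4, −40 to 0 °C
Reagents that add atoms: none
Why: Proposed new method: potassium 2,2,6,6-tetramethylpiperidide metalates aryl and acetal C–H positions reversibly, and only the benzylic 2-potassio-1,3-dioxane can leave this equilibrium, by homolysis of its O–C(secondary) bond to a caged aryl-ester ketyl radical anion/secondary alkyl radical pair that recombines at carbon (a stepwise, non-pericyclic acetal [1,2]-Wittig shift); this contracts each 1,3-dioxane to a 2-aryl-tetrahydrofuran-2-olate and forms the C7–C8 and C7'–C8' bonds, the secondary carbon migrating in preference to the primary one and recombination being possible only to the cis-fused bicycle, so both threitol stereocentres are carried over with retention as C8 and C8' (both S), while the hemiketal centres are erased by NaBH4 reduction of the ring-opened aryl ketones; the closest known reaction types are the [1,2]-Wittig ring contraction of 2-aryl cyclic ethers and the retentive acetal [1,2]-Wittig rearrangement of benzyl glycosides to C-glycosides.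

Step 6
Reactants: 10 (2S,3S)-tetraol
Product: 11 (1S,2R,5S,6R)-2,6-bis[3,5-dimethoxy-4-(triisopropylsilyloxy)phenyl]-3,7-dioxabicyclo[3.3.0]octane
Conditions: 10-camphorsulfonic acid (10 mol%), CH2Cl2, 4 Å molecular sieves, 0 °C to rt
Reagents that add atoms: none
Why: Acid ionises both benzylic alcohols to silyloxy-stabilised benzyl cations that are trapped by the 1,4-related primary alcohols (SN1 cyclodehydration), so all C7 epimers converge on the cis-fused furofuran with each aryl trans to the neighbouring ring bond (exo; 7R,7'R as dictated by 8S,8'S).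

Step 7
Reactants: 11 bis-TIPS ether of (7R,7'R,8S,8'S)-syringaresinol
Product: 12 mono-TIPS ether of (7R,7'R,8S,8'S)-syringaresinol
Conditions: TBAF (1.0 equiv), THF, −40 °C; aq. NH4Cl; recovered 11 and diphenol recycled
Reagents that add atoms: none
Why: Fluoride-mediated desilylation with one equivalent statistically unmasks one of the two equivalent phenols of the C2-symmetric core, which is the only desymmetrisation the route needs.

Step 8
Reactants: 13 catechol
Product: 14 guaiacol
Conditions: Me2SO4 (1.0 equiv), NaOH, H2O, 50 °C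
Reagents that add atoms: dimethyl sulfate COS(=O)(=O)OC
Why: Williamson O-methylation with one equivalent stops largely at the monoether because the monoanion reacts faster than the remaining, less acidic phenol.

Step 9
Reactants: 14 guaiacol; 15 glyoxylic acid
Product: 17 vanillin, via 4-hydroxy-3-methoxymandelic acid 16 (not isolated)
Conditions: NaOH, H2O, 30 °C; then air, CuSO4 (cat.), 95 °C; H2SO4
Reagents that add atoms: none
Why: Electrophilic aromatic hydroxyalkylation of the phenolate para to OH by glyoxylate followed by copper-catalysed aerobic oxidative decarboxylation is the industrial vanillin process.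

Step 10
Reactants: 17 vanillin
Product: 18 vanillin acetate
Conditions: Ac2O, pyridine, DMAP (cat.), CH2Cl2, rt
Reagents that add atoms: acetic anhydride CC(=O)OC(C)=O
Why: Acetylation masks the phenol as an ester that tolerates boron and magnesium enolates and is later removed by LiBH4 without a separate step.

Step 11
Reactants: 19 bromoacetyl bromide
Product: 20 4-benzyl-3-(bromoacetyl)oxazolidin-2-one
Conditions: 4-benzyloxazolidin-2-one (enantiomer chosen for the configuration of 23), n-BuLi, THF, −78 °C; then 19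
Reagents that add atoms: 4-benzyloxazolidin-2-one O=C1NC(Cc2ccccc2)CO1
Why: N-acylation of the lithiated oxazolidinone by the acid bromide at low temperature is much faster than displacement of the primary bromide.

Step 12
Reactants: 19 bromoacetyl bromide
Product: 21 4-benzyl-3-(bromoacetyl)oxazolidin-2-one (enantiomer of 20)
Conditions: 4-benzyloxazolidin-2-one (enantiomer opposite to that of step 11), n-BuLi, THF, −78 °C; then 19
Reagents that add atoms: 4-benzyloxazolidin-2-one O=C1NC(Cc2ccccc2)CO1
Why: Same N-acylation as in step 11 with the enantiomeric auxiliary.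

Step 13
Reactants: 12 mono-TIPS syringaresinol; 20 bromoacetyl imide
Product: 22 ring S1 aryloxyacetyl imide of the auxiliary
Conditions: K2CO3, acetone, rt
Reagents that add atoms: none
Why: Williamson ether synthesis in which the phenoxide displaces the activated α-bromo imide bromide by SN2; no stereocentre is involved.

Step 14
Reactants: 22 ring S1 aryloxyacetyl imide; 18 vanillin acetate
Product: 23 syn aldol adduct with (2S,3R)-3-(4-acetoxy-3-methoxyphenyl)-3-hydroxy-2-aryloxypropanoyl imide
Conditions: Bu2BOTf, i-Pr2NEt, CH2Cl2, −78 to 0 °C; 18, −78 to 0 °C; pH 7 buffer, MeOH, H2O2, 0 °C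
Reagents that add atoms: none
Why: Evans syn aldol in which the (Z)-dibutylboron enolate adds through a Zimmerman–Traxler chair with one face shielded by the benzyl auxiliary of the chosen handedness, setting C8 and C7 of unit B as the syn pair that is (7R,8R)-threo after reduction.

Step 15
Reactants: 23 syn aldol adduct
Product: 24 unit B (7R,8R)-diol with free ring B phenol
Conditions: LiBH4, THF–MeOH, 0 °C to rt; aq. NH4Cl
Reagents that add atoms: none
Why: LiBH4 reductively cleaves the N-acyl oxazolidinone to the primary alcohol without epimerising C8 and at the same time reduces off the aryl acetate.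

Step 16
Reactants: 24 unit B diol phenol; 20 or 21 bromoacetyl imide (enantiomer chosen for the configuration of unit A in 28)
Product: 25 ring B aryloxyacetyl imide of the auxiliary
Conditions: K2CO3, acetone, rt
Reagents that add atoms: none
Why: Williamson etherification under carbonate is selective for the phenoxide over the two aliphatic hydroxyls.

Step 17
Reactants: 25 ring B aryloxyacetyl imide
Product: 26 ring S2 phenol
Conditions: TBAF, AcOH (1:1), THF, 0 °C
Reagents that add atoms: none
Why: Buffered fluoride desilylation cleaves the aryl silyl ether and leaves the imide and the benzylic ethers untouched.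

Step 18
Reactants: 26 ring S2 phenol; 20 or 21 bromoacetyl imide (enantiomer chosen for the configuration of unit C in 28)
Product: 27 bis-imide with enantiomeric auxiliaries on ring B and ring S2
Conditions: K2CO3, acetone, rt
Reagents that add atoms: none
Why: Williamson etherification of the only free phenol installs the second glycolate with the enantiomeric auxiliary.

Step 19
Reactants: 27 bis-imide; 18 vanillin acetate (2.5 equiv)
Product: 28 bis anti-aldol adduct as tetrakis(trimethylsilyl) ether
Conditions: MgCl2 (0.5 equiv), Et3N, TMSCl, EtOAc, rt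
Reagents that add atoms: chlorotrimethylsilane C[Si](C)(C)Cl
Why: Evans MgCl2-catalysed direct anti-aldol in which each chelated (Z)-magnesium enolate adds to the non-enolisable aldehyde through a boat transition state on the face remote from its benzyl group, so, with auxiliaries of the appropriate handedness, the ring B arm gives unit A (7R,8S) and the ring S2 arm unit C (7S,8R), while TMSCl silylates the aldolates (turnover) and the two hydroxyls of unit B.

Step 20
Reactants: 28 bis anti-aldol adduct
Product: 29 CNP0316493.1 (target)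
Conditions: LiBH4, THF–MeOH, 0 °C to rt; then aq. citric acid
Reagents that add atoms: none
Why: LiBH4 reduces both imides to primary alcohols and both aryl acetates to phenols, and methanolysis removes the four trimethylsilyl ethers, none of which touches a stereocentre.

**Compound list**

1 | p-cresol | Cc1ccc(O)cc1 | starting material
2 | 2,6-dibromo-4-methylphenol | Cc1cc(Br)c(O)c(Br)c1 | intermediate
3 | 2,6-dibromo-4-(dibromomethyl)phenol | BrC(Br)c1cc(Br)c(O)c(Br)c1 | intermediate
4 | 3,5-dibromo-4-hydroxybenzaldehyde | O=Cc1cc(Br)c(O)c(Br)c1 | intermediate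
5 | syringaldehyde | COc1cc(C=O)cc(OC)c1O | intermediate
6 | 3,5-dimethoxy-4-(triisopropylsilyloxy)benzaldehyde | COc1cc(C=O)cc(OC)c1O[Si](C(C)C)(C(C)C)C(C)C | intermediate
7 | D-threitol, (2R,3R)-butane-1,2,3,4-tetrol | OC[C@@H](O)[C@H](O)CO | starting material
8 | 1,3:2,4-di-O-[(S)-3,5-dimethoxy-4-(triisopropylsilyloxy)benzylidene]-D-threitol (cis-fused bis-1,3-dioxane, aryl groups equatorial) | COc1cc(cc(OC)c1O[Si](C(C)C)(C(C)C)C(C)C)[C@H]1OC[C@H]2O[C@@H](c3cc(OC)c(O[Si](C(C)C)(C(C)C)C(C)C)c(OC)c3)OC[C@H]2O1 | intermediate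
9 | (1S,5S)-2,6-bis[3,5-dimethoxy-4-(triisopropylsilyloxy)phenyl]-3,7-dioxabicyclo[3.3.0]octane-2,6-diol (bis-hemiketal, C2/C6 unassigned) | COc1cc(cc(OC)c1O[Si](C(C)C)(C(C)C)C(C)C)C1(O)OC[C@@H]2[C@H]1COC2(O)c1cc(OC)c(O[Si](C(C)C)(C(C)C)C(C)C)c(OC)c1 | intermediate
10 | (2S,3S)-1,4-bis[3,5-dimethoxy-4-(triisopropylsilyloxy)phenyl]-2,3-bis(hydroxymethyl)butane-1,4-diol (C1/C4 epimers) | COc1cc(cc(OC)c1O[Si](C(C)C)(C(C)C)C(C)C)C(O)[C@H](CO)[C@@H](CO)C(O)c1cc(OC)c(O[Si](C(C)C)(C(C)C)C(C)C)c(OC)c1 | intermediate
11 | bis-TIPS ether of (7R,7'R,8S,8'S)-syringaresinol | COc1cc(cc(OC)c1O[Si](C(C)C)(C(C)C)C(C)C)[C@@H]1OC[C@@H]2[C@H]1CO[C@H]2c1cc(OC)c(O[Si](C(C)C)(C(C)C)C(C)C)c(OC)c1 | intermediate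
12 | mono-TIPS ether of (7R,7'R,8S,8'S)-syringaresinol | COc1cc(cc(OC)c1O)[C@@H]1OC[C@@H]2[C@H]1CO[C@H]2c1cc(OC)c(O[Si](C(C)C)(C(C)C)C(C)C)c(OC)c1 | intermediate
13 | catechol | Oc1ccccc1O | starting material
14 | guaiacol | COc1ccccc1O | intermediate
15 | glyoxylic acid | O=CC(=O)O | starting material
16 | 4-hydroxy-3-methoxymandelic acid | COc1cc(ccc1O)C(O)C(=O)O | intermediate
17 | vanillin | COc1cc(C=O)ccc1O | intermediate
18 | vanillin acetate (4-formyl-2-methoxyphenyl acetate) | COc1cc(C=O)ccc1OC(C)=O | intermediate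
19 | bromoacetyl bromide | BrCC(Br)=O | starting material
20 | 4-benzyl-3-(bromoacetyl)oxazolidin-2-one (one enantiomer; auxiliary stereochemistry not shown in any of the structures) | O=C(CBr)N1C(Cc2ccccc2)COC1=O | intermediate
21 | 4-benzyl-3-(bromoacetyl)oxazolidin-2-one (enantiomer of 20) | O=C(CBr)N1C(Cc2ccccc2)COC1=O | intermediate
22 | 12 with the ring S1 phenol as O–CH2–C(=O)–N imide of the auxiliary | O=C(COc3c(OC)cc([C@@H]4OC[C@@H]5[C@H]4CO[C@H]5c4cc(OC)c(O[Si](C(C)C)(C(C)C)C(C)C)c(OC)c4)cc3OC)N6C(Cc7ccccc7)COC6=O | intermediate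
23 | syn aldol adduct: (2S,3R)-3-(4-acetoxy-3-methoxyphenyl)-3-hydroxy-2-(ring S1 aryloxy)propanoyl imide of the auxiliary; ring S2 OTIPS | CC(=O)Oc2ccc([C@@H](O)[C@@H](C(=O)N6C(Cc7ccccc7)COC6=O)Oc3c(OC)cc([C@@H]4OC[C@@H]5[C@H]4CO[C@H]5c4cc(OC)c(O[Si](C(C)C)(C(C)C)C(C)C)c(OC)c4)cc3OC)cc2OC | intermediate
24 | unit B (7R,8R)-threo diol on ring S1, free ring B phenol, ring S2 OTIPS | Oc2ccc([C@@H](O)[C@@H](CO)Oc3c(OC)cc([C@@H]4OC[C@@H]5[C@H]4CO[C@H]5c4cc(OC)c(O[Si](C(C)C)(C(C)C)C(C)C)c(OC)c4)cc3OC)cc2OC | intermediate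
25 | 24 with the ring B phenol as O–CH2–C(=O)–N imide of the auxiliary | O=C(COc2ccc([C@@H](O)[C@@H](CO)Oc3c(OC)cc([C@@H]4OC[C@@H]5[C@H]4CO[C@H]5c4cc(OC)c(O[Si](C(C)C)(C(C)C)C(C)C)c(OC)c4)cc3OC)cc2OC)N6C(Cc7ccccc7)COC6=O | intermediate
26 | 25 with free ring S2 phenol | O=C(COc2ccc([C@@H](O)[C@@H](CO)Oc3c(OC)cc([C@@H]4OC[C@@H]5[C@H]4CO[C@H]5c4cc(OC)c(O)c(OC)c4)cc3OC)cc2OC)N6C(Cc7ccccc7)COC6=O | intermediate
27 | bis-imide: ring B O–CH2–CO–auxiliary and ring S2 O–CH2–CO–(enantiomeric auxiliary) | O=C(COc2ccc([C@@H](O)[C@@H](CO)Oc3c(OC)cc([C@@H]4OC[C@@H]5[C@H]4CO[C@H]5c4cc(OC)c(OCC(=O)N8C(Cc9ccccc9)COC8=O)c(OC)c4)cc3OC)cc2OC)N6C(Cc7ccccc7)COC6=O | intermediate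
28 | bis anti-aldol adduct, tetrakis-TMS ether: unit A (2R,3R)-imide of the auxiliary, unit C (2S,3S)-imide of the enantiomeric auxiliary, two aryl acetates, unit B as bis-TMS ether | COc1cc([C@@H](O[Si](C)(C)C)[C@H](C(=O)N6C(Cc7ccccc7)COC6=O)Oc2ccc([C@@H](O[Si](C)(C)C)[C@@H](CO[Si](C)(C)C)Oc3c(OC)cc([C@@H]4OC[C@@H]5[C@H]4CO[C@H]5c4cc(OC)c(O[C@H](C(=O)N8C(Cc9ccccc9)COC8=O)[C@@H](O[Si](C)(C)C)c5ccc(OC(C)=O)c(OC)c5)c(OC)c4)cc3OC)cc2OC)ccc1OC(C)=O | intermediate
29 | CNP0316493.1 | COc1cc([C@@H](O)[C@H](CO)Oc2ccc([C@@H](O)[C@@H](CO)Oc3c(OC)cc([C@@H]4OC[C@@H]5[C@H]4CO[C@H]5c4cc(OC)c(O[C@H](CO)[C@@H](O)c5ccc(O)c(OC)c5)c(OC)c4)cc3OC)cc2OC)ccc1O | target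

**Totals**
Total step count: 20. Longest linear sequence: 15 steps (steps 1–7, then 13–20).

**Steps most likely to fail**

Step 5 (the proposed double acetal [1,2]-Wittig ring contraction). Risks are competing aryl metalation, migration of the primary instead of the secondary carbon, and opening of the hemiketal alkoxide to an enolisable ketone before reduction. The fallback uses known chemistry, sets out from 5 and comes back at 11. Syringaldehyde 5 is olefinated with Ph3P=CHCO2Et in toluene at 100 °C to ethyl (E)-sinapate F1, which DIBAL-H in toluene at −78 °C reduces to (E)-sinapyl alcohol F2. Oxidative β–β dimerisation of F2 with FeCl3 in aqueous acetone gives racemic syringaresinol, and preparative HPLC on cellulose tris(3,5-dimethylphenylcarbamate) separates (7R,7'R,8S,8'S)-syringaresinol F3 from its enantiomer (7S,7'S,8R,8'R)-syringaresinol F4, which is discarded. Silylation of F3 with TIPSOTf and 2,6-lutidine gives 11.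

Step 19 (double magnesium anti-aldol). The MgCl2 protocol is established for N-acyl oxazolidinones with aromatic aldehydes, but not for aryloxyacetyl imides or on a substrate of this size, so both the anti and the facial selectivity are at risk. The fallback makes both units syn with the boron aldol and then inverts C7; it sets out from 24 and comes back at 29. Phenol 24 is alkylated with 21 (K2CO3, acetone) to the ring B imide F5, and its diol is acetylated (Ac2O, pyridine, DMAP) to diacetate F6. TBAF/AcOH gives the ring S2 phenol F7, which is alkylated with 20 to the bis-imide F8, carrying on each arm the auxiliary enantiomer that delivers the drawn configuration of F9. A double Evans syn aldol (Bu2BOTf, i-Pr2NEt, then 18) gives the bis syn-adduct F9 with C8 correct and C7 epimeric in units A and C. A double Mitsunobu reaction (4-nitrobenzoic acid, PPh3, DIAD) inverts both benzylic carbinols to the bis(4-nitrobenzoate) F10, and LiBH4 in THF–MeOH removes both auxiliaries and all ester groups to give 29.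

Step 13 (alkylation of the hindered 2,6-dimethoxyphenoxide with the bromoacetyl imide; the same operation recurs in steps 16 and 18). The risk is attack of the phenoxide at the imide carbonyl instead of at CH2Br. The fallback builds the imide after the ether; it sets out from 12 and comes back at 22. Phenol 12 is alkylated with allyl bromoacetate (K2CO3, DMF) to the allyl aryloxyacetate F11. Pd(PPh3)4 with morpholine removes the allyl group to give the aryloxyacetic acid F12, which is coupled with the 4-benzyloxazolidin-2-one of step 11 (DCC, DMAP, CH2Cl2) to give 22.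

**Further compounds**
F1 | step 5 | ethyl (E)-sinapate | CCOC(=O)/C=C/c1cc(OC)c(O)c(OC)c1
F2 | step 5 | (E)-sinapyl alcohol | OC/C=C/c1cc(OC)c(O)c(OC)c1
F3 | step 5 | (7R,7'R,8S,8'S)-syringaresinol | COc1cc(cc(OC)c1O)[C@@H]1OC[C@@H]2[C@H]1CO[C@H]2c1cc(OC)c(O)c(OC)c1
F4 | step 5 | (7S,7'S,8R,8'R)-syringaresinol | COc1cc(cc(OC)c1O)[C@H]1OC[C@H]2[C@@H]1CO[C@@H]2c1cc(OC)c(O)c(OC)c1
F5 | step 19 | 24 with the ring B phenol as O–CH2–CO imide of the auxiliary (as 25, but with the auxiliary enantiomer chosen for unit A of the syn adduct F9) | O=C(COc2ccc([C@@H](O)[C@@H](CO)Oc3c(OC)cc([C@@H]4OC[C@@H]5[C@H]4CO[C@H]5c4cc(OC)c(O[Si](C(C)C)(C(C)C)C(C)C)c(OC)c4)cc3OC)cc2OC)N6C(Cc7ccccc7)COC6=O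
F6 | step 19 | unit B diacetate of F5 | O=C(COc2ccc([C@@H](OC(C)=O)[C@@H](COC(C)=O)Oc3c(OC)cc([C@@H]4OC[C@@H]5[C@H]4CO[C@H]5c4cc(OC)c(O[Si](C(C)C)(C(C)C)C(C)C)c(OC)c4)cc3OC)cc2OC)N6C(Cc7ccccc7)COC6=O
F7 | step 19 | F6 with free ring S2 phenol | O=C(COc2ccc([C@@H](OC(C)=O)[C@@H](COC(C)=O)Oc3c(OC)cc([C@@H]4OC[C@@H]5[C@H]4CO[C@H]5c4cc(OC)c(O)c(OC)c4)cc3OC)cc2OC)N6C(Cc7ccccc7)COC6=O
F8 | step 19 | bis-imide diacetate: enantiomeric auxiliaries on ring B and ring S2 | O=C(COc2ccc([C@@H](OC(C)=O)[C@@H](COC(C)=O)Oc3c(OC)cc([C@@H]4OC[C@@H]5[C@H]4CO[C@H]5c4cc(OC)c(OCC(=O)N8C(Cc9ccccc9)COC8=O)c(OC)c4)cc3OC)cc2OC)N6C(Cc7ccccc7)COC6=O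
F9 | step 19 | bis syn-aldol adduct (units A and C epimeric at C7) | COc1cc([C@H](O)[C@H](C(=O)N6C(Cc7ccccc7)COC6=O)Oc2ccc([C@@H](OC(C)=O)[C@@H](COC(C)=O)Oc3c(OC)cc([C@@H]4OC[C@@H]5[C@H]4CO[C@H]5c4cc(OC)c(O[C@H](C(=O)N8C(Cc9ccccc9)COC8=O)[C@H](O)c5ccc(OC(C)=O)c(OC)c5)c(OC)c4)cc3OC)cc2OC)ccc1OC(C)=O
F10 | step 19 | bis(4-nitrobenzoate) with C7 inverted in units A and C | COc1cc([C@@H](OC(=O)c2ccc(cc2)[N+](=O)[O-])[C@H](C(=O)N6C(Cc7ccccc7)COC6=O)Oc2ccc([C@@H](OC(C)=O)[C@@H](COC(C)=O)Oc3c(OC)cc([C@@H]4OC[C@@H]5[C@H]4CO[C@H]5c4cc(OC)c(O[C@H](C(=O)N8C(Cc9ccccc9)COC8=O)[C@@H](OC(=O)c5ccc(cc5)[N+](=O)[O-])c5ccc(OC(C)=O)c(OC)c5)c(OC)c4)cc3OC)cc2OC)ccc1OC(C)=O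
F11 | step 13 | allyl (ring S1 aryloxy)acetate of 12 | C=CCOC(=O)COc3c(OC)cc([C@@H]4OC[C@@H]5[C@H]4CO[C@H]5c4cc(OC)c(O[Si](C(C)C)(C(C)C)C(C)C)c(OC)c4)cc3OC
F12 | step 13 | (ring S1 aryloxy)acetic acid of 12 | OC(=O)COc3c(OC)cc([C@@H]4OC[C@@H]5[C@H]4CO[C@H]5c4cc(OC)c(O[Si](C(C)C)(C(C)C)C(C)C)c(OC)c4)cc3OC
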